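The flask is to be stopped early: target does not last in the red run, which reads 17.5% at 0.100 h but 0.2% at 4.00 h.

| setting | red | violet | flask |
|---|---|---|---|
| substrate | 0.15 M | 0.15 M | 0.15 M |
| catalyst | 1.7 mol% | 3.8 mol% | 2.5 mol% |
| remark | run made earlier | run made earlier |  |
| time |  |  | 4.0 h |

| run | time / h | target / % | substrate / % |
|---|---|---|---|
| red | 0.0417 | 14.3 | 66.6 |
| red | 0.100 | 17.5 | 37.9 |
| red | 0.250 | 7.4 | 8.7 |
| red | 0.667 | 0.7 | 0 |
| red | 1.50 | 0.8 | 0 |
| red | 4.00 | 0.2 | 0 |
| violet | 0.0417 | 27.8 | 49.0 |
| violet | 0.100 | 24.8 | 18.3 |
| violet | 0.250 | 5.2 | 1.8 |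
| violet | 0.667 | 0.9 | 0.1 |
| violet | 1.50 | 0 | 0.4 |
| violet | 4.00 | 0 | 0 |

(readings scatter by 0.5 percentage points)

* the best time, 4.0 h at the latest, for target
* the amount of target, in percent of the substrate charged, at that time

- the earlier runs were read with a standard deviation of 0.5 percentage points

1. Catalyst loading, by hand. Taking the catalyst as unchanged, substrate decays pseudo-first-order, so one reading per run gives a constant: 9.70 h⁻¹ for red and 17.0 h⁻¹ for violet, both with the scatter of their readings. The constant climbs by 347 h⁻¹ per unit of loading, taken as a fraction. The straight line leaves 3.81 h⁻¹ at zero loading, read as a substrate loss without catalyst.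

2. The recipe's loading. By this line the flask's catalysed route is reckoned at 8.67 h⁻¹, faster than the other, with a reckoned share of 69.5% of the substrate. The turnover count is 27.8, that share over the loading.

3. Substrate charge. Both runs stood at 0.15 M, so the readings say nothing about changing it, and it stays at 0.15 M.

4. Time. Red reads its highest target at 0.100 h, violet at 0.0417 h with 27.8%. The flask's loading lies between theirs, so its peak is expected between those times and heights.

5. The forecast, taking target formation as “roughly proportional to catalyst”, names 0.07 h and 23%. The flask gives 22.5% at 0.0702 h, inside that bracket in time and height.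

    substrate + catalyst → catalyst + target (k = 38.9 M⁻¹ min⁻¹)
    substrate → side product (k = 0.0617 min⁻¹)
    target → over-reaction product (k = 0.270 min⁻¹)

6. At 4.0 h the flask holds 0% target and 70.3% over-reaction product, which is where the catalysed route ends. That is 28.1 turnovers against the 27.8 reckoned. The neighbour with 0.62 mol% catalyst, reckoned the same way, has a share of 36.1% and a count of 58.2. It ends with 37.0% over-reaction product, or 59.7 turnovers, and 63.0% side product, and its best target is 7.52%.

The earlier runs and the new flask were computed on assumed constants, and the scatter is random.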